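**Plan**
1. The retrosynthesis first cuts C7''–C8'' of the glycerol arm (aldol), then the aryl O–CH2 bond of a glycolate imide; this gives aldehyde 21, bromoacetyl imide 19 and furofuran phenol 15.
2. The aldol is possible because C8'' carries the aryl ether oxygen and lies between carbinol C7'' and C9''. With C9'' raised from CH2OH to an N-acyl oxazolidinone, C8'' is the enolisable carbon of a glycolate and C7'' the carbonyl carbon of a syringaldehyde; the threo C7''–OH/C8''–OAr pair is the syn-aldol pattern.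
3. The furofuran is cut at both O–CH2 bonds (O–C9' of ring A, O–C9 of ring B), then at C7–C8 (lactone aldol) and C7'–C8' (amine-catalysed aldol), back to methyl 4-oxobutanoate and two protected aldehydes.
4. Forward: temporary gamma-lactone (C9 carbonyl, O–C9'), second aldol, LiAlH4, ring A by mesylate displacement, ring B by fluoride-triggered displacement, etherification, aldol, reductive removal of the auxiliary, deallylation.
5. Stereochemistry: C7'/C8' from D-proline (anti); C8 from trans addition on the lactone; C7 from the erythro-selective potassium enolate aldol; both ring closures occur at CH2 carbons, so the benzylic centres are retained (guaiacyl exo, syringyl endo); C7''/C8'' from (S)-4-benzyloxazolidin-2-one.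

Key step: step 11

Remark: lignan numbering is used (C7–C9 guaiacyl half and C7'–C9' syringyl half of the furofuran, C7''–C9'' glycerol arm); the target is read as 7R,8S,7'S,8'S,7''R,8''R, that is guaiacyl exo and syringyl endo on the cis-fused bicycle with a threo arm, and 4-(allyloxy)-3-methoxybenzaldehyde is taken as purchasable.

Step 1
Reactants: 1 syringaldehyde
Product: 2 3,5-dimethoxy-4-(triisopropylsilyloxy)benzaldehyde
Conditions: TIPSCl, imidazole, DMF, rt
Reagents that add atoms: chlorotriisopropylsilane (TIPSCl), CC(C)[Si](Cl)(C(C)C)C(C)C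
Why: Silyl ether formation on the hindered phenol gives a group that should survive the amine, hydride and amide-base steps and falls to fluoride in step 7.

Step 2
Reactants: 2 3,5-dimethoxy-4-(triisopropylsilyloxy)benzaldehyde; 3 methyl 4-oxobutanoate
Product: 6 (4S)-4-{(S)-hydroxy[3,5-dimethoxy-4-(triisopropylsilyloxy)phenyl]methyl}dihydrofuran-2(3H)-one, via aldol aldehyde 4 (not isolated), via diol ester 5 (not isolated)
Conditions: D-proline (20 mol%), DMF, 4 °C, slow addition of 3; then MeOH, NaBH4, 0 °C; aq. NH4Cl work-up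
Reagents that add atoms: none
Why: The proline-catalysed enamine cross-aldol of donor aldehyde 3 with the non-enolisable aldehyde 2 proceeds through the hydrogen-bonded chair transition state to the anti aldol, the D-catalyst setting C7' as S and C8' as R, and in-situ NaBH4 reduction of the labile formyl group lets the primary alcohol close the gamma-lactone on the methyl ester.

Step 3
Reactants: 6 (4S)-4-{(S)-hydroxy[3,5-dimethoxy-4-(triisopropylsilyloxy)phenyl]methyl}dihydrofuran-2(3H)-one
Product: 7 (4S)-4-{(S)-(tert-butyldimethylsilyloxy)[3,5-dimethoxy-4-(triisopropylsilyloxy)phenyl]methyl}dihydrofuran-2(3H)-one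
Conditions: TBSOTf, 2,6-lutidine, CH2Cl2, −78 to 0 °C
Reagents that add atoms: tert-butyldimethylsilyl triflate (TBSOTf), CC(C)(C)[Si](C)(C)OS(=O)(=O)C(F)(F)F
Why: Silyl ether formation with a silyl triflate and a hindered pyridine base masks the secondary benzylic alcohol for the enolate chemistry without touching the lactone.

Step 4
Reactants: 7 (4S)-4-{(S)-(tert-butyldimethylsilyloxy)[3,5-dimethoxy-4-(triisopropylsilyloxy)phenyl]methyl}dihydrofuran-2(3H)-one; 8 4-(allyloxy)-3-methoxybenzaldehyde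
Product: 10 (3R,4S)-3-{(R)-[4-(allyloxy)-3-methoxyphenyl](hydroxy)methyl}-4-{(S)-(tert-butyldimethylsilyloxy)[3,5-dimethoxy-4-(triisopropylsilyloxy)phenyl]methyl}dihydrofuran-2(3H)-one, via potassium enolate 9 (not isolated)
Conditions: KN(SiMe3)2, THF, −78 °C; then 8, −78 °C, short contact time; AcOH quench at −78 °C
Reagents that add atoms: none
Why: In this lactone enolate aldol the potassium enolate should add anti to the C8' substituent (trans lactone, setting C8) and, under kinetic control through an open transition state, give the erythro (syn) carbinol at C7, as is known for potassium enolates of beta-substituted gamma-butyrolactones with aromatic aldehydes.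

Step 5
Reactants: 10 the aldol lactone
Product: 11 (1R,2S,3S,4S)-1-[4-(allyloxy)-3-methoxyphenyl]-4-(tert-butyldimethylsilyloxy)-4-[3,5-dimethoxy-4-(triisopropylsilyloxy)phenyl]-2,3-bis(hydroxymethyl)butan-1-ol
Conditions: LiAlH4, THF, 0 °C; aq. potassium sodium tartrate work-up
Reagents that add atoms: none
Why: Hydride reduction of the temporary lactone to the 1,4-diol should leave the silyl ethers, the allyl ether and all four stereocentres untouched.

Step 6
Reactants: 11 the triol
Product: 13 [(2R,3S,4S)-2-[4-(allyloxy)-3-methoxyphenyl]-4-{(S)-(tert-butyldimethylsilyloxy)[3,5-dimethoxy-4-(triisopropylsilyloxy)phenyl]methyl}tetrahydrofuran-3-yl]methyl methanesulfonate, via bis-mesylate 12 (not isolated)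
Conditions: MsCl (2.2 equiv), pyridine, 0 °C to rt
Reagents that add atoms: methanesulfonyl chloride (MsCl), CS(=O)(=O)Cl
Why: The two primary alcohols are sulfonylated selectively and the free C7 hydroxyl displaces the C9' mesylate in a 5-exo-tet Williamson closure with retention at C7 (closure on C9 would give an oxetane), so ring A forms with the guaiacyl group trans to C9.

Step 7
Reactants: 13 the tetrahydrofuran mesylate
Product: 15 4-{(1S,3aS,4R,6aS)-4-[4-(allyloxy)-3-methoxyphenyl]tetrahydro-1H,3H-furo[3,4-c]furan-1-yl}-2,6-dimethoxyphenol, via hydroxy mesylate 14 (not isolated)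
Conditions: Bu4NF (3 equiv), THF, 0 °C to rt; AcOH quench
Reagents that add atoms: none
Why: Fluoride cleaves both silyl ethers and the freed C7' alkoxide displaces the remaining primary mesylate (5-exo-tet Williamson closure) with retention at C7', which places the syringyl group endo on the cis-fused bicycle and frees the one phenol needed next.

Step 8
Reactants: 16 (S)-4-benzyloxazolidin-2-one; 17 bromoacetyl bromide
Product: 19 (S)-4-benzyl-3-(bromoacetyl)oxazolidin-2-one, via lithium salt 18 (not isolated)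
Conditions: n-BuLi, THF, −78 °C; then 17, −78 °C
Reagents that add atoms: none
Why: N-Acylation of the lithiated oxazolidinone by the acid bromide is fast at low temperature and leaves the alpha-bromide for the ether formation.

Step 9
Reactants: 15 the furofuran phenol; 19 (S)-4-benzyl-3-(bromoacetyl)oxazolidin-2-one
Product: 20 (S)-4-benzyl-3-{[4-((1S,3aS,4R,6aS)-4-[4-(allyloxy)-3-methoxyphenyl]tetrahydro-1H,3H-furo[3,4-c]furan-1-yl)-2,6-dimethoxyphenoxy]acetyl}oxazolidin-2-one
Conditions: K2CO3, acetone, rt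
Reagents that add atoms: none
Why: In this Williamson etherification the 2,6-dimethoxyphenoxide should displace the activated alpha-bromide faster than it attacks the imide carbonyl, installing the glycolate unit and its auxiliary in one operation.

Step 10
Reactants: 1 syringaldehyde
Product: 21 4-(allyloxy)-3,5-dimethoxybenzaldehyde
Conditions: allyl bromide, K2CO3, DMF, rt
Reagents that add atoms: allyl bromide, C=CCBr
Why: Williamson allylation gives an aldehyde whose phenol protection matches that on the guaiacyl ring, so both are removed together in the last step.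

Step 11
Reactants: 20 the aryloxyacetyl imide; 21 4-(allyloxy)-3,5-dimethoxybenzaldehyde
Product: 24 (S)-4-benzyl-3-{(2S,3R)-3-[4-(allyloxy)-3,5-dimethoxyphenyl]-3-hydroxy-2-(ArO)propanoyl}oxazolidin-2-one (ArO = the furofuranyl-2,6-dimethoxyphenoxy group of 20), via boron enolate 22 (not isolated), via boron aldolate 23 (not isolated)
Conditions: Bu2BOTf, iPr2NEt, CH2Cl2, −78 to 0 °C; then 21, −78 to 0 °C; then pH 7 buffer, MeOH, H2O2, 0 °C
Reagents that add atoms: none
Why: Soft enolisation of the aryloxyacetyl imide gives the Z-configured dibutylboron enolate, which adds to aldehyde 21 through a closed Zimmerman–Traxler chair; the closest known reaction type is the Evans syn-aldol of alkoxy- and aryloxyacetyl (glycolate) oxazolidinones with aromatic aldehydes. No ring is closed. The Z-enolate in the chair fixes the syn (threo) relation of C7'' and C8'', and the benzyl group of the (S)-auxiliary, with the two imide carbonyls opposed because boron has no free site for chelation, shields one enolate face so that C8'' becomes S in the adduct (R once C9'' is reduced) and C7'' becomes R. The step needs reagent control that overrides the remote furofuran stereocentres and reaction at a single position; the auxiliary secures the first, and the imide CH2 being the only acidic C–H beside a non-enolisable aldehyde secures the second. The amine-buffered medium at low temperature is chosen to keep the acid-sensitive endo benzylic ether at C7' intact. The oxidative work-up cleaves the boron aldolate to the free carbinol.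

Step 12
Reactants: 24 the syn-aldol imide
Product: 25 (1R,2R)-1-[4-(allyloxy)-3,5-dimethoxyphenyl]-2-(ArO)propane-1,3-diol (ArO as in 20)
Conditions: LiBH4, MeOH (1 equiv), THF, 0 °C
Reagents that add atoms: none
Why: Reductive cleavage of the N-acyl oxazolidinone by LiBH4 releases the auxiliary and returns C9'' to the alcohol level of the target without touching C7'' or C8''.

Step 13
Reactants: 25 the bis-allyl ether diol
Product: 26 (1R,2R)-1-(4-hydroxy-3,5-dimethoxyphenyl)-2-{4-[(1S,3aS,4R,6aS)-4-(4-hydroxy-3-methoxyphenyl)tetrahydro-1H,3H-furo[3,4-c]furan-1-yl]-2,6-dimethoxyphenoxy}propane-1,3-diol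
Conditions: Pd(PPh3)4 (5 mol%), morpholine, THF, rt
Reagents that add atoms: none
Why: In this Tsuji–Trost deallylation zerovalent palladium ionises both aryl allyl ethers to pi-allyl complexes that morpholine captures, freeing the two phenols under near-neutral, non-reductive conditions that should spare the benzylic ethers and the benzylic alcohol.

**Compound list**
1 | syringaldehyde (4-hydroxy-3,5-dimethoxybenzaldehyde) | COc1cc(C=O)cc(OC)c1O | starting material
2 | 3,5-dimethoxy-4-(triisopropylsilyloxy)benzaldehyde | COc1cc(C=O)cc(OC)c1O[Si](C(C)C)(C(C)C)C(C)C | intermediate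
3 | methyl 4-oxobutanoate | COC(=O)CCC=O | starting material
4 | methyl (3R,4S)-3-formyl-4-hydroxy-4-[3,5-dimethoxy-4-(triisopropylsilyloxy)phenyl]butanoate (anti aldol aldehyde) | O=C[C@H](CC(=O)OC)[C@H](O)c1cc(OC)c(O[Si](C(C)C)(C(C)C)C(C)C)c(OC)c1 | intermediate (not isolated)
5 | methyl (3S,4S)-4-hydroxy-3-(hydroxymethyl)-4-[3,5-dimethoxy-4-(triisopropylsilyloxy)phenyl]butanoate (diol ester) | OC[C@H](CC(=O)OC)[C@H](O)c1cc(OC)c(O[Si](C(C)C)(C(C)C)C(C)C)c(OC)c1 | intermediate (not isolated)
6 | (4S)-4-{(S)-hydroxy[3,5-dimethoxy-4-(triisopropylsilyloxy)phenyl]methyl}dihydrofuran-2(3H)-one | O=C1OC[C@@H]([C@H](O)c2cc(OC)c(O[Si](C(C)C)(C(C)C)C(C)C)c(OC)c2)C1 | intermediate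
7 | (4S)-4-{(S)-(tert-butyldimethylsilyloxy)[3,5-dimethoxy-4-(triisopropylsilyloxy)phenyl]methyl}dihydrofuran-2(3H)-one | O=C1OC[C@@H]([C@H](O[Si](C)(C)C(C)(C)C)c2cc(OC)c(O[Si](C(C)C)(C(C)C)C(C)C)c(OC)c2)C1 | intermediate
8 | 4-(allyloxy)-3-methoxybenzaldehyde | C=CCOc1ccc(C=O)cc1OC | starting material
9 | potassium enolate of lactone 7 (C8 deprotonated) | [K+].[O-]C1=C[C@H]([C@H](O[Si](C)(C)C(C)(C)C)c2cc(OC)c(O[Si](C(C)C)(C(C)C)C(C)C)c(OC)c2)CO1 | intermediate (not isolated)
10 | (3R,4S)-3-{(R)-[4-(allyloxy)-3-methoxyphenyl](hydroxy)methyl}-4-{(S)-(tert-butyldimethylsilyloxy)[3,5-dimethoxy-4-(triisopropylsilyloxy)phenyl]methyl}dihydrofuran-2(3H)-one | O=C1OC[C@@H]([C@H](O[Si](C)(C)C(C)(C)C)c2cc(OC)c(O[Si](C(C)C)(C(C)C)C(C)C)c(OC)c2)[C@@H]1[C@@H](O)c1ccc(OCC=C)c(OC)c1 | intermediate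
11 | (1R,2S,3S,4S)-1-[4-(allyloxy)-3-methoxyphenyl]-4-(tert-butyldimethylsilyloxy)-4-[3,5-dimethoxy-4-(triisopropylsilyloxy)phenyl]-2,3-bis(hydroxymethyl)butan-1-ol | COc1cc([C@H](O)[C@H](CO)[C@@H](CO)[C@H](O[Si](C)(C)C(C)(C)C)c2cc(OC)c(O[Si](C(C)C)(C(C)C)C(C)C)c(OC)c2)ccc1OCC=C | intermediate
12 | bis(methanesulfonate) of the two primary alcohols of 11 | COc1cc([C@H](O)[C@H](COS(C)(=O)=O)[C@@H](COS(C)(=O)=O)[C@H](O[Si](C)(C)C(C)(C)C)c2cc(OC)c(O[Si](C(C)C)(C(C)C)C(C)C)c(OC)c2)ccc1OCC=C | intermediate (not isolated)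
13 | [(2R,3S,4S)-2-[4-(allyloxy)-3-methoxyphenyl]-4-{(S)-(tert-butyldimethylsilyloxy)[3,5-dimethoxy-4-(triisopropylsilyloxy)phenyl]methyl}tetrahydrofuran-3-yl]methyl methanesulfonate | COc1cc([C@@H]2OC[C@@H]([C@H](O[Si](C)(C)C(C)(C)C)c3cc(OC)c(O[Si](C(C)C)(C(C)C)C(C)C)c(OC)c3)[C@H]2COS(C)(=O)=O)ccc1OCC=C | intermediate
14 | doubly desilylated hydroxy mesylate from 13 (free C7' hydroxyl and free phenol) | COc1cc([C@@H]2OC[C@@H]([C@H](O)c3cc(OC)c(O)c(OC)c3)[C@H]2COS(C)(=O)=O)ccc1OCC=C | intermediate (not isolated)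
15 | 4-{(1S,3aS,4R,6aS)-4-[4-(allyloxy)-3-methoxyphenyl]tetrahydro-1H,3H-furo[3,4-c]furan-1-yl}-2,6-dimethoxyphenol (7R,8S,7'S,8'S) | COc1cc([C@@H]2OC[C@@H]3[C@H]2CO[C@@H]3c2cc(OC)c(O)c(OC)c2)ccc1OCC=C | intermediate
16 | (S)-4-benzyloxazolidin-2-one | O=C1OC[C@H](Cc2ccccc2)N1 | starting material
17 | bromoacetyl bromide | BrCC(Br)=O | starting material
18 | lithium salt of 16 (N-lithiated) | [Li+].O=C1OC[C@H](Cc2ccccc2)[N-]1 | intermediate (not isolated)
19 | (S)-4-benzyl-3-(bromoacetyl)oxazolidin-2-one | O=C1OC[C@H](Cc2ccccc2)N1C(=O)CBr | intermediate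
20 | (S)-4-benzyl-3-{[4-((1S,3aS,4R,6aS)-4-[4-(allyloxy)-3-methoxyphenyl]tetrahydro-1H,3H-furo[3,4-c]furan-1-yl)-2,6-dimethoxyphenoxy]acetyl}oxazolidin-2-one | COc1cc([C@@H]2OC[C@@H]3[C@H]2CO[C@@H]3c2cc(OC)c(OCC(=O)N3[C@@H](Cc4ccccc4)COC3=O)c(OC)c2)ccc1OCC=C | intermediate
21 | 4-(allyloxy)-3,5-dimethoxybenzaldehyde | C=CCOc1c(OC)cc(C=O)cc1OC | intermediate
22 | Z-configured dibutylboron enolate of 20 | COc1cc([C@@H]2OC[C@@H]3[C@H]2CO[C@@H]3c2cc(OC)c(O/C=C(\OB(CCCC)CCCC)N3[C@@H](Cc4ccccc4)COC3=O)c(OC)c2)ccc1OCC=C | intermediate (not isolated)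
23 | dibutylboron aldolate of 24 (boron on the C7'' oxygen) | COc1cc([C@@H]2OC[C@@H]3[C@H]2CO[C@@H]3c2cc(OC)c(O[C@H](C(=O)N3[C@@H](Cc4ccccc4)COC3=O)[C@H](OB(CCCC)CCCC)c3cc(OC)c(OCC=C)c(OC)c3)c(OC)c2)ccc1OCC=C | intermediate (not isolated)
24 | (S)-4-benzyl-3-{(2S,3R)-3-[4-(allyloxy)-3,5-dimethoxyphenyl]-3-hydroxy-2-(ArO)propanoyl}oxazolidin-2-one (ArO = the furofuranyl-2,6-dimethoxyphenoxy group of 20) | COc1cc([C@@H]2OC[C@@H]3[C@H]2CO[C@@H]3c2cc(OC)c(O[C@H](C(=O)N3[C@@H](Cc4ccccc4)COC3=O)[C@H](O)c3cc(OC)c(OCC=C)c(OC)c3)c(OC)c2)ccc1OCC=C | intermediate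
25 | (1R,2R)-1-[4-(allyloxy)-3,5-dimethoxyphenyl]-2-(ArO)propane-1,3-diol (ArO as in 20) | COc1cc([C@@H]2OC[C@@H]3[C@H]2CO[C@@H]3c2cc(OC)c(O[C@H](CO)[C@H](O)c3cc(OC)c(OCC=C)c(OC)c3)c(OC)c2)ccc1OCC=C | intermediate
26 | (1R,2R)-1-(4-hydroxy-3,5-dimethoxyphenyl)-2-{4-[(1S,3aS,4R,6aS)-4-(4-hydroxy-3-methoxyphenyl)tetrahydro-1H,3H-furo[3,4-c]furan-1-yl]-2,6-dimethoxyphenoxy}propane-1,3-diol | COc1cc([C@@H]2OC[C@@H]3[C@H]2CO[C@@H]3c2cc(OC)c(O[C@H](CO)[C@H](O)c3cc(OC)c(O)c(OC)c3)c(OC)c2)ccc1O | target

**Summary**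
Total step count: 13. Longest linear sequence: 11 steps (steps 1, 2, 3, 4, 5, 6, 7, 9, 11, 12, 13, from syringaldehyde).

Steps most likely to fail:

Step 11. The Lewis acid may ionise the endo benzylic ether at C7' during enolisation (epimerisation toward the exo series), or the hindered glycolate may enolise incompletely. The fallback sets out from 15 and comes back at 25. Phenol 15 is etherified with methyl bromoacetate (K2CO3, acetone) to the methyl aryloxyacetate F7. Its lithium enolate (LiN(SiMe3)2, THF, −78 °C) adds to 21 without stereocontrol, forming the same C7''–C8'' bond under purely basic conditions and giving the beta-hydroxy ester mixture F8. Dess–Martin periodinane oxidises the mixture to the single beta-keto ester F9. Transfer hydrogenation with dynamic kinetic resolution (RuCl(p-cymene)[(S,S)-TsDPEN], HCO2H/Et3N 1:2, CH2Cl2) is expected to give the syn (2S,3R) hydroxy ester F10, the aryl ketone being reduced to the R carbinol while C8'' equilibrates through the enol. LiBH4 in THF then reduces the ester to 25.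

Step 4. Face selectivity at the aldehyde carbon may be poor, or the potassium aldolate may equilibrate by retro-aldol, giving an erythro/threo mixture at C7. The fallback sets out from 7 and comes back at 13. The aldol is run with LiN(SiMe3)2 without regard to C7, giving 10 together with its C7 epimer, the threo aldol lactone F4. LiAlH4 reduces both to 11 and the C7-epimeric triol F5. Catalytic camphorsulfonic acid in CH2Cl2 at 0 °C ionises the guaiacyl carbinol of both epimers to the same benzylic cation, which the C9' hydroxyl captures to give the favoured 2,3-trans tetrahydrofuran, the primary alcohol F6. This ring A closure is stereoconvergent, and C7' stays masked as its silyl ether. MsCl and Et3N in CH2Cl2 at 0 °C convert F6 into 13.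

Step 2. The enamine may add too slowly to the electron-rich, doubly ortho-substituted aldehyde, so that self-condensation of 3 takes over and the anti selectivity erodes. The fallback sets out from 2 and comes back at 6. Oxazolidinone 16 is acylated (n-BuLi, then methyl 4-chloro-4-oxobutanoate, THF, −78 °C) to the succinyl imide F1. The MgCl2-catalysed anti-aldol of F1 with 2 (MgCl2 10 mol%, Et3N, Me3SiCl, EtOAc, rt) should give the (2R,3S) anti adduct as its trimethylsilyl ether F2, through a chelated Z-enolate attacked on the face opposite the benzyl group. NaBH4 in THF–water cleaves the imide to the primary alcohol, which closes on the methyl ester to the trimethylsilyl ether of 6, lactone F3. Citric acid in MeOH removes the silyl group and gives 6.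

Further compounds
F1 | step 2 | (S)-4-benzyl-3-(4-methoxy-4-oxobutanoyl)oxazolidin-2-one | COC(=O)CCC(=O)N1[C@@H](Cc2ccccc2)COC1=O
F2 | step 2 | methyl (3R,4S)-3-[(S)-4-benzyl-2-oxooxazolidine-3-carbonyl]-4-[3,5-dimethoxy-4-(triisopropylsilyloxy)phenyl]-4-(trimethylsilyloxy)butanoate | COC(=O)C[C@@H](C(=O)N1[C@@H](Cc2ccccc2)COC1=O)[C@H](O[Si](C)(C)C)c1cc(OC)c(O[Si](C(C)C)(C(C)C)C(C)C)c(OC)c1
F3 | step 2 | (4S)-4-{(S)-[3,5-dimethoxy-4-(triisopropylsilyloxy)phenyl](trimethylsilyloxy)methyl}dihydrofuran-2(3H)-one | O=C1OC[C@@H]([C@H](O[Si](C)(C)C)c2cc(OC)c(O[Si](C(C)C)(C(C)C)C(C)C)c(OC)c2)C1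
F4 | step 4 | C7 epimer of 10 (threo aldol lactone) | O=C1OC[C@@H]([C@H](O[Si](C)(C)C(C)(C)C)c2cc(OC)c(O[Si](C(C)C)(C(C)C)C(C)C)c(OC)c2)[C@@H]1[C@H](O)c1ccc(OCC=C)c(OC)c1
F5 | step 4 | C7 epimer of triol 11 | COc1cc([C@@H](O)[C@H](CO)[C@@H](CO)[C@H](O[Si](C)(C)C(C)(C)C)c2cc(OC)c(O[Si](C(C)C)(C(C)C)C(C)C)c(OC)c2)ccc1OCC=C
F6 | step 4 | [(2R,3S,4S)-2-[4-(allyloxy)-3-methoxyphenyl]-4-{(S)-(tert-butyldimethylsilyloxy)[3,5-dimethoxy-4-(triisopropylsilyloxy)phenyl]methyl}tetrahydrofuran-3-yl]methanol | COc1cc([C@@H]2OC[C@@H]([C@H](O[Si](C)(C)C(C)(C)C)c3cc(OC)c(O[Si](C(C)C)(C(C)C)C(C)C)c(OC)c3)[C@H]2CO)ccc1OCC=C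
F7 | step 11 | methyl [4-((1S,3aS,4R,6aS)-4-[4-(allyloxy)-3-methoxyphenyl]tetrahydro-1H,3H-furo[3,4-c]furan-1-yl)-2,6-dimethoxyphenoxy]acetate | COc1cc([C@@H]2OC[C@@H]3[C@H]2CO[C@@H]3c2cc(OC)c(OCC(=O)OC)c(OC)c2)ccc1OCC=C
F8 | step 11 | methyl 3-[4-(allyloxy)-3,5-dimethoxyphenyl]-3-hydroxy-2-(ArO)propanoate (ArO as in 20; mixture at C2 and C3) | COc1cc([C@@H]2OC[C@@H]3[C@H]2CO[C@@H]3c2cc(OC)c(OC(C(=O)OC)C(O)c3cc(OC)c(OCC=C)c(OC)c3)c(OC)c2)ccc1OCC=C
F9 | step 11 | methyl 3-[4-(allyloxy)-3,5-dimethoxyphenyl]-3-oxo-2-(ArO)propanoate (ArO as in 20; C2 configurationally labile) | COc1cc([C@@H]2OC[C@@H]3[C@H]2CO[C@@H]3c2cc(OC)c(OC(C(=O)OC)C(=O)c3cc(OC)c(OCC=C)c(OC)c3)c(OC)c2)ccc1OCC=C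
F10 | step 11 | methyl (2S,3R)-3-[4-(allyloxy)-3,5-dimethoxyphenyl]-3-hydroxy-2-(ArO)propanoate (ArO as in 20) | COc1cc([C@@H]2OC[C@@H]3[C@H]2CO[C@@H]3c2cc(OC)c(O[C@H](C(=O)OC)[C@H](O)c3cc(OC)c(OCC=C)c(OC)c3)c(OC)c2)ccc1OCC=C
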